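I rank these four flasks by one number, and I commit to it before I see them.

the same everywhere: substrate 0.010 M

| charge | coupling partner | second reagent | third reagent | temperature | remark | time |
|---|---|---|---|---|---|---|
| violet | 0.60 equiv | 0.75 equiv | 2 equiv | −10 °C | run made earlier |  |
| teal | 0.60 equiv | 1.1 equiv | 2 equiv | 23 °C | run made earlier |  |
| Monday's | 0.600 equiv | 1.50 equiv | 2.00 equiv | 5 °C |  | 4.0 min |
| Tuesday's | 0.600 equiv | 1.50 equiv | 2.00 equiv | −15 °C |  | 4.0 min |
| Wednesday's | 0.600 equiv | 1.50 equiv | 2.00 equiv | 35 °C |  | 4.0 min |
| Friday's | 0.600 equiv | 1.50 equiv | 2.00 equiv | −25 °C |  | 4.0 min |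

violet run (percent of the substrate charged)

| time / min | intermediate A / % | target / % | substrate / % |
|---|---|---|---|
| 0.667 | 13.6 | 0 | 86.8 |
| 1.33 | 22.6 | 0 | 77.8 |
| 2.00 | 29.4 | 0.1 | 70.8 |
| 4.00 | 41.1 | 0.3 | 58.4 |
| 8.00 | 49.7 | 0 | 48.7 |

teal run (percent of the substrate charged)

| time / s | intermediate A / % | target / % | substrate / % |
|---|---|---|---|
| 20.0 | 44.2 | 0.2 | 53.2 |
| 40.0 | 49.2 | 0.5 | 45.5 |
| 60.0 | 48.7 | 0.6 | 42.4 |
| 80.0 | 45.9 | 0.2 | 40.9 |
| 90.0 | 44.4 | 0.7 | 40.6 |

(each reading ± 0.5 percentage points)

* ranking by amount of intermediate A, in percent of the substrate charged, from high to low, at 4.0 min (Monday's / Tuesday's / Wednesday's / Friday's)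
* the amount of intermediate A, in percent of the substrate charged of the flask you put first, at 4.0 min
* the amount of intermediate A, in percent of the substrate charged of the flask you put last, at 4.0 min

- the earlier runs were read with a standard deviation of 0.5 percentage points
- a reading or a percentage of target counts all its forms, free or not

In teal, substrate stalls at 40.6 %, close to what the charge leaves, so the coupling partner is the limiting reagent and 0.600 equiv caps intermediate A. By 90.0 s teal has lost 15 percentage points from substrate plus intermediate A, which reads as a drain of 0.225 /min. Violet's loss at 8.00 min is 1.6 points against a scatter of 0.5 points per reading, too little for me to read a temperature step from, so I lend the drain the temperature step of the coupling, which runs 16.5 times faster in teal than in violet. I also assume the drain is pseudo-first-order in second reagent.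

My number is the drain number, the drain constant at the flask's temperature and charge times the reading time, in Monday's 0.267; where the coupling finishes early, I take the cap times exp(−number) as what stands. Monday's number gives 46.0 %. Wednesday's is 3.40, which gives 2.00 %. One number isn't enough there, because in my reckoning Wednesday's second reagent can fall to 60.0 % of its charge, and at the mean of that range I get 3.95 %. I reckon Friday's coupling unfinished: its reading time equals 1.12 min of violet's, where violet reads between 13.6 % and 22.6 %. Tuesday's equals 2.62 min, which is longer than Friday's, so I rank Tuesday's above Friday's.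

The forecast gives Monday's > Tuesday's > Friday's > Wednesday's, with 52 % (44 % to 58 %) and 2.5 % (0.5 % to 8 %), holding that the drain "is steeper in temperature". My order is the same, but my two amounts differ.

The flasks give Monday's > Tuesday's > Friday's > Wednesday's, with 44.3 % and 7.59 %.

    substrate + coupling partner → intermediate A (k = 2.60 /M/s, Ea = 54.0 kJ/mol)
    second reagent + intermediate A → intermediate B (k = 0.0990 /M/s, Ea = 49.0 kJ/mol)
    third reagent + intermediate B → target (k = 0.00830 /M/s, Ea = 60.0 kJ/mol)
    intermediate B → side product (k = 4.80 × 10⁻⁴ /s, Ea = 91.0 kJ/mol)
    crystals ⇌ target, rate k5*(cs5 - [target]) while solid is left; crystals form when [target] > cs5 (solubility = 7.50 mM, k = 0.0540 /s)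
    (constants at 5 °C)

Monday's holds 44.3 % against the 46.0 % its number gave. At 4.00 min in Monday's, intermediate A is made at 0.381 of the rate at which it is used up, each step taken net. With Monday's recipe at 0.040 M and the equivalents held, the number rises to 1.07, which reads 20.6 %, and that flask holds 19.7 %.

Readings and results are calculated on assumed constants; the scatter is artificial.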